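## Retrosynthetic overview
1. **Feature the strategy rests on:** ring B (C3a, C4, C5, C6, C6a) is a 2,3-diarylcyclopentenone whose α′ carbon C6a also bears the ring A carbonyl C1, so O1 and O6 can share one Lewis acid. C3 is sp2 in the target, but it is carried as an sp3 centre that steers the ring closure and is removed afterwards.
2. **End game (backwards):** sevenfold O-demethylation, then C2=C3 by Saegusa–Ito oxidation, then C6a–OH by hydroxylation of the cis-fused β-diketone.
3. **Key disconnection C3a–C4:** polarised Nazarov closure of a 2-(2,3-diarylacryloyl)-4-styrylcyclopent-2-enone. Ring A is bought as a cyclopentene, and ring B is the only ring that is made.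
4. **C6–C6a:** Nozaki–Hiyama–Kishi coupling of a 2-iodo-4-styrylcyclopentenone with a Perkin-derived (E)-2,3-diarylacrolein, then oxidation.
5. **Relay centre:** nickel-catalysed anti substitution of enantiopure cis-4-acetoxycyclopent-2-enol by an (E)-styrylborate, then oxidation and α-iodination.

Key step: step 10

**Remark on numbering.** Bicyclic compounds keep the pentalene numbering of the target (C1 ketone, C2, C3 styryl carbon, C3a, C4, C5, C6 ketone, C6a). C1, C2, C3 and C4 of the monocyclic cyclopentenones become C1, C6a, C3a and C3. The target is read as (3aS,6aS), with H-3a and 6a-OH cis.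

**Assumption.** Monoacetate 9 is bought enantiopure; both antipodes are sold.

## Route

Step 1
Reactants: 1 3,4,5-trimethoxyphenylacetic acid; 2 3,5-dimethoxybenzaldehyde
Product: 3 (E)-3-(3,5-dimethoxyphenyl)-2-(3,4,5-trimethoxyphenyl)prop-2-enoic acid (aryl groups cis)
Conditions: Ac2O, Et3N, 110 °C; then aq. HCl
Reagents that add atoms: none
Why: Perkin condensation (arylacetic acid variant), in which the mixed-anhydride enolate of 1 adds to 2 and loss of acetate gives the (E)-acid with carboxyl trans to the β-aryl group as the favoured, crystalline isomer.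

Step 2
Reactants: 3 (E)-2,3-diarylacrylic acid
Product: 5 (E)-3-(3,5-dimethoxyphenyl)-N-methoxy-N-methyl-2-(3,4,5-trimethoxyphenyl)prop-2-enamide, via acyl imidazole 4 (not isolated)
Conditions: CDI, CH2Cl2, rt; then MeNH(OMe)·HCl, rt
Reagents that add atoms: N,O-dimethylhydroxylamine hydrochloride, CNOC.Cl; 1,1'-carbonyldiimidazole, O=C(n1ccnc1)n1ccnc1 (its imidazolyl group is found in 4 only)
Why: Acyl-imidazole activation followed by aminolysis is a standard Weinreb amide synthesis and leaves the trisubstituted alkene geometry untouched.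

Step 3
Reactants: 5 Weinreb amide
Product: 6 (E)-3-(3,5-dimethoxyphenyl)-2-(3,4,5-trimethoxyphenyl)prop-2-enal
Conditions: i-Bu2AlH, THF, −78 °C; then aq. potassium sodium tartrate
Reagents that add atoms: none
Why: Hydride reduction of a Weinreb amide stops at the chelated tetrahedral aluminate, so the enal is released only on work-up, without 1,4- or over-reduction.

Step 4
Reactants: 7 1-ethynyl-3,5-dimethoxybenzene
Product: 8 2-[(E)-2-(3,5-dimethoxyphenyl)ethenyl]-4,4,5,5-tetramethyl-1,3,2-dioxaborolane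
Conditions: HBpin, Cp2ZrHCl (10 mol %), Et3N (10 mol %), neat, 60 °C
Reagents that add atoms: pinacolborane, CC1(C)OBOC1(C)C
Why: Zirconocene-catalysed syn hydroboration of a terminal arylalkyne puts boron on the terminal carbon and gives only the (E)-alkenylboronate.

Step 5
Reactants: 8 (E)-styrylboronate; 9 (1S,4R)-cis-4-acetoxycyclopent-2-en-1-ol
Product: 11 (1S,4R)-4-[(E)-2-(3,5-dimethoxyphenyl)ethenyl]cyclopent-2-en-1-ol (styryl trans to OH), via lithium alkenylborate 10 (not isolated)
Conditions: 8, n-BuLi, THF, 0 °C; then 9, NiCl2(PPh3)2 (10 mol %), t-BuCN, NaI, THF, rt → 45 °C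
Reagents that add atoms: n-butyllithium, [Li]CCCC (its butyl group and lithium are found in 10 only)
Why: Nickel-catalysed allylic substitution of the cyclopentenediol monoacetate with a lithium alkenylborate, in which zerovalent nickel ionises the acetate with inversion, the alkenyl group passes from boron to nickel and reductive elimination with retention at the allyl terminus remote from the hydroxyl gives the trans-1,4 product, so the relay centre is set by net inversion of the purchased C–OAc centre.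

Step 6
Reactants: 11 trans-4-styrylcyclopentenol
Product: 12 (4R)-4-[(E)-2-(3,5-dimethoxyphenyl)ethenyl]cyclopent-2-en-1-one
Conditions: DMP, NaHCO3, CH2Cl2, 0 °C → rt
Reagents that add atoms: none
Why: Dess–Martin oxidation of the secondary allylic alcohol runs under near-neutral conditions that spare the doubly allylic C4–H, and reaching the 4-substituted enone this way fixes the position of the alkene without relying on an unselective enolisation of a 3-substituted cyclopentanone.

Step 7
Reactants: 12 (4R)-4-styrylcyclopent-2-enone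
Product: 13 (4R)-4-[(E)-2-(3,5-dimethoxyphenyl)ethenyl]-2-iodocyclopent-2-en-1-one
Conditions: I2, pyridine/CH2Cl2 (1:1), 0 °C → rt, dark
Reagents that add atoms: iodine, [I][I]
Why: α-Iodination of an enone by the Baylis–Hillman-type sequence (pyridine adds at C3, the enolate is iodinated at C2, pyridine is expelled) is specific for C2, and the weak base leaves C4 alone.

Step 8
Reactants: 13 iodoenone; 6 (E)-2,3-diarylacrolein
Product: 14 (4R)-2-[(E)-3-(3,5-dimethoxyphenyl)-1-hydroxy-2-(3,4,5-trimethoxyphenyl)prop-2-enyl]-4-[(E)-2-(3,5-dimethoxyphenyl)ethenyl]cyclopent-2-en-1-one (both carbinol epimers)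
Conditions: CrCl2 (4 equiv), NiCl2 (2 mol %), DMF, rt
Reagents that add atoms: none
Why: Nozaki–Hiyama–Kishi coupling, in which the nickel-catalysed alkenylchromium reagent from the vinyl iodide adds 1,2 to the hindered enal under neutral conditions and gives the Baylis–Hillman-type carbinol without touching the ketone or C4–H; the carbinol configuration is irrelevant because it is oxidised next.

Step 9
Reactants: 14 bis-allylic carbinol
Product: 15 (4R)-2-[(E)-3-(3,5-dimethoxyphenyl)-2-(3,4,5-trimethoxyphenyl)prop-2-enoyl]-4-[(E)-2-(3,5-dimethoxyphenyl)ethenyl]cyclopent-2-en-1-one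
Conditions: DMP, NaHCO3, CH2Cl2, 0 °C; short filtration, used at once
Reagents that add atoms: none
Why: Dess–Martin oxidation of the bis-allylic alcohol gives the alkylidene β-diketone under buffered, non-nucleophilic conditions, which matters because its ring alkene is a strong Michael acceptor and its C4–H (later H-3) is vinylogously acidic.

Step 10
Reactants: 15 2-(2,3-diarylacryloyl)-4-styrylcyclopent-2-enone
Product: 16 (3R,3aR,6aR)-4-(3,5-dimethoxyphenyl)-3-[(E)-2-(3,5-dimethoxyphenyl)ethenyl]-5-(3,4,5-trimethoxyphenyl)-2,3,3a,6a-tetrahydropentalene-1,6-dione (cis-fused; styryl cis to H-3a)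
Conditions: Cu(OTf)2 (10 mol %), ClCH2CH2Cl, 0 °C → rt
Reagents that add atoms: none
Why: Cu(OTf)2 binds O1 and O6 of 15 in a six-membered chelate, which holds C6a=C3a s-trans to C6=O and turns the cross-conjugated dienone into a polarised pentadienyl cation with an electron-poor terminus C3a (two acyl groups on C6a) and an electron-rich terminus C4 (trimethoxyphenyl donor on C5). Thermal conrotatory 4π electrocyclisation joins C3a to C4 and closes ring B as a five-membered carbocycle (electrocyclic, formally 5-endo closure); the closest known reaction type is the Lewis-acid-catalysed polarised Nazarov cyclisation of alkylidene β-dicarbonyl dienones. The oxyallyl intermediate is a copper β-diketonate at C6a and an aryl-stabilised cation at C5, so only H-4 can be lost, the tetrasubstituted C4=C5 enone forms regioselectively, and the released acid protonates C6a and frees the catalyst. C3a is set by torquoselectivity: the arm carrying C4 rotates onto the face of ring A opposite to the styryl group on the adjacent C3, which leaves H-3a cis to the styryl group. C6a is set by protonation under thermodynamic control, since the β-diketone equilibrates and only the cis-fused bicyclo[3.3.0]octane is within reach. The step therefore needs facial selectivity, secured by the C3 substituent next to the reacting terminus, and survival of the vinylogously acidic H-3, secured by a non-basic catalyst, low temperature and freshly made 15.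

Step 11
Reactants: 16 cis-fused β-diketone
Product: 17 (3R,3aS,6aS)-4-(3,5-dimethoxyphenyl)-3-[(E)-2-(3,5-dimethoxyphenyl)ethenyl]-6a-hydroxy-5-(3,4,5-trimethoxyphenyl)-2,3,3a,6a-tetrahydropentalene-1,6-dione
Conditions: 2-(phenylsulfonyl)-3-phenyloxaziridine, DBU (20 mol %), CH2Cl2, −20 → 0 °C
Reagents that add atoms: 2-(phenylsulfonyl)-3-phenyloxaziridine, O=S(=O)(N1OC1c1ccccc1)c1ccccc1
Why: Electrophilic hydroxylation of the β-diketone enolate with a Davis oxaziridine (which does not epoxidise the styrene) can deliver oxygen only on the convex face, because a trans-fused bicyclo[3.3.0]octane is out of reach, so C3a dictates C6a; making C6a quaternary before C3 is erased also keeps ring A from ever tautomerising to a cyclopentadienol that would scramble C3a.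

Step 12
Reactants: 17 6a-hydroxy diketone
Product: 18 (3S,3aS,6aS)-bis-silyl compound: 1-trimethylsilyloxy C1=C2 enol ether and 6a-trimethylsilyl ether of 17 (geometry at C3, C3a and C6a unchanged)
Conditions: TMSOTf, Et3N, CH2Cl2, 0 °C
Reagents that add atoms: trimethylsilyl triflate, C[Si](C)(C)OS(=O)(=O)C(F)(F)F
Why: Soft enolisation gives a single silyl enol ether because C2 is the only α-position left (C6a is quaternary and C6 has no α-hydrogen), and the tertiary alcohol is capped in the same operation, which blocks retro-Claisen and α-ketol pathways.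

Step 13
Reactants: 18 silyl enol ether
Product: 19 (3aS,6aS)-4-(3,5-dimethoxyphenyl)-3-[(E)-2-(3,5-dimethoxyphenyl)ethenyl]-5-(3,4,5-trimethoxyphenyl)-6a-trimethylsilyloxy-3a,6a-dihydropentalene-1,6-dione
Conditions: Pd(OAc)2 (1.1 equiv), MeCN, rt
Reagents that add atoms: none
Why: Saegusa–Ito oxidation, in which Pd(OAc)2 converts the silyl enol ether into a C2-bound palladium enolate whose only β-hydrogen is the doubly allylic H-3, so syn β-hydride elimination gives the C2=C3 enone conjugated with the styryl group and erases the relay centre, while C3a stays fixed because it is locked cis to the quaternary C6a.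

Step 14
Reactants: 19 heptamethyl ether, 6a-O-silyl
Product: 20 CNP0306657.1, (3aS,6aS)-4-(3,5-dihydroxyphenyl)-3-[(E)-2-(3,5-dihydroxyphenyl)ethenyl]-6a-hydroxy-5-(3,4,5-trihydroxyphenyl)-3a,6a-dihydropentalene-1,6-dione
Conditions: BBr3 (excess), CH2Cl2, −78 °C → rt; then ice-water
Reagents that add atoms: none
Why: Boron tribromide cleavage of aryl methyl ethers (bromide attacks the methyl group of each boron-bound ether) is the usual last step for permethylated stilbenoids; the C6a oxygen cannot ionise because the cation would sit between two carbonyl groups, the silyl ether is lost on aqueous work-up, and no stereocentre is touched.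

## Compound list
1 | 3,4,5-trimethoxyphenylacetic acid | COc1cc(CC(=O)O)cc(OC)c1OC | starting material
2 | 3,5-dimethoxybenzaldehyde | COc1cc(C=O)cc(OC)c1 | starting material
3 | (E)-3-(3,5-dimethoxyphenyl)-2-(3,4,5-trimethoxyphenyl)prop-2-enoic acid | OC(=O)/C(c1cc(OC)c(OC)c(OC)c1)=C/c1cc(OC)cc(OC)c1 | intermediate
4 | (E)-3-(3,5-dimethoxyphenyl)-1-(imidazol-1-yl)-2-(3,4,5-trimethoxyphenyl)prop-2-en-1-one (not isolated) | O=C(n1ccnc1)/C(c1cc(OC)c(OC)c(OC)c1)=C/c1cc(OC)cc(OC)c1 | intermediate
5 | (E)-3-(3,5-dimethoxyphenyl)-N-methoxy-N-methyl-2-(3,4,5-trimethoxyphenyl)prop-2-enamide | CON(C)C(=O)/C(c1cc(OC)c(OC)c(OC)c1)=C/c1cc(OC)cc(OC)c1 | intermediate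
6 | (E)-3-(3,5-dimethoxyphenyl)-2-(3,4,5-trimethoxyphenyl)prop-2-enal | O=C/C(c1cc(OC)c(OC)c(OC)c1)=C/c1cc(OC)cc(OC)c1 | intermediate
7 | 1-ethynyl-3,5-dimethoxybenzene | C#Cc1cc(OC)cc(OC)c1 | starting material
8 | 2-[(E)-2-(3,5-dimethoxyphenyl)ethenyl]-4,4,5,5-tetramethyl-1,3,2-dioxaborolane | CC1(C)OB(/C=C/c2cc(OC)cc(OC)c2)OC1(C)C | intermediate
9 | (1S,4R)-cis-4-acetoxycyclopent-2-en-1-ol | O[C@H]1C[C@@H](OC(C)=O)C=C1 | starting material
10 | lithium butyl[(E)-2-(3,5-dimethoxyphenyl)ethenyl](pinacolato)borate (not isolated) | [Li+].CCCC[B-]1(/C=C/c2cc(OC)cc(OC)c2)OC(C)(C)C(C)(C)O1 | intermediate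
11 | (1S,4R)-4-[(E)-2-(3,5-dimethoxyphenyl)ethenyl]cyclopent-2-en-1-ol (trans) | O[C@H]1C[C@H](/C=C/c2cc(OC)cc(OC)c2)C=C1 | intermediate
12 | (4R)-4-[(E)-2-(3,5-dimethoxyphenyl)ethenyl]cyclopent-2-en-1-one | O=C1C[C@H](/C=C/c2cc(OC)cc(OC)c2)C=C1 | intermediate
13 | (4R)-4-[(E)-2-(3,5-dimethoxyphenyl)ethenyl]-2-iodocyclopent-2-en-1-one | O=C1C[C@H](/C=C/c2cc(OC)cc(OC)c2)C=C1I | intermediate
14 | (4R)-2-[(E)-1-hydroxy-2,3-diarylprop-2-enyl]-4-styrylcyclopent-2-en-1-one, both carbinol epimers | O=C1C[C@H](/C=C/c2cc(OC)cc(OC)c2)C=C1C(O)/C(c1cc(OC)c(OC)c(OC)c1)=C/c1cc(OC)cc(OC)c1 | intermediate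
15 | (4R)-2-[(E)-3-(3,5-dimethoxyphenyl)-2-(3,4,5-trimethoxyphenyl)prop-2-enoyl]-4-[(E)-2-(3,5-dimethoxyphenyl)ethenyl]cyclopent-2-en-1-one (Nazarov precursor) | O=C1C[C@H](/C=C/c2cc(OC)cc(OC)c2)C=C1C(=O)/C(c1cc(OC)c(OC)c(OC)c1)=C/c1cc(OC)cc(OC)c1 | intermediate
16 | (3R,3aR,6aR)-cis-fused bicyclic β-diketone (Nazarov product) | O=C1C[C@H](/C=C/c2cc(OC)cc(OC)c2)[C@H]2C(c3cc(OC)cc(OC)c3)=C(c3cc(OC)c(OC)c(OC)c3)C(=O)[C@@H]12 | intermediate
17 | (3R,3aS,6aS)-6a-hydroxy diketone | O=C1C[C@H](/C=C/c2cc(OC)cc(OC)c2)[C@H]2C(c3cc(OC)cc(OC)c3)=C(c3cc(OC)c(OC)c(OC)c3)C(=O)[C@@]12O | intermediate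
18 | (3S,3aS,6aS)-C1=C2 trimethylsilyl enol ether, 6a-O-trimethylsilyl ether | C[Si](C)(C)OC1=C[C@H](/C=C/c2cc(OC)cc(OC)c2)[C@H]2C(c3cc(OC)cc(OC)c3)=C(c3cc(OC)c(OC)c(OC)c3)C(=O)[C@@]12O[Si](C)(C)C | intermediate
19 | (3aS,6aS)-heptamethyl ether of the target, 6a-O-trimethylsilyl | O=C1C=C(/C=C/c2cc(OC)cc(OC)c2)[C@H]2C(c3cc(OC)cc(OC)c3)=C(c3cc(OC)c(OC)c(OC)c3)C(=O)[C@@]12O[Si](C)(C)C | intermediate
20 | CNP0306657.1, (3aS,6aS) | O=C1C=C(/C=C/c2cc(O)cc(O)c2)[C@H]2C(c3cc(O)cc(O)c3)=C(c3cc(O)c(O)c(O)c3)C(=O)[C@@]12O | target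

## Step count
- Total step count: 14.
- Longest linear sequence: 11 steps (7 → 20, steps 4–14). The aldehyde branch (steps 1–3) joins at step 8.

## Steps most likely to fail

**Step 10.**
- **What may go wrong:**
  - Lewis-acid-promoted γ-enolisation of the dienone (shift of C3a=C6a to C3=C3a) may wipe out the relay centre before ring closure.
  - Torquoselectivity may be weak.
  - The trimethoxyphenyl ring may attack C3a in a Friedel–Crafts manner.
  - The β-diketone product may hold the copper back.
- **Fallback:** stereocontrol moves from the relay centre to the catalyst, and the styryl group is brought in afterwards. The fallback sets out from 6 and comes back at 17.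
  - Commercial 2-iodocyclopent-2-en-1-one (O=C1CCC=C1I) is coupled with 6 (CrCl2, cat. NiCl2, DMF) to the carbinol F1.
  - Dess–Martin periodinane oxidises F1 to the achiral 2-(2,3-diarylacryloyl)cyclopent-2-enone F2.
  - An enantioselective Nazarov cyclisation of this chelating dienone with Cu(OTf)2 and a chiral bis(oxazoline) ligand (t-Bu-box, the antipode that leads to the 3aR,6aR series) gives the styryl-free bicyclic β-diketone F3.
  - Oxaziridine hydroxylation as in step 11 gives the 6a-hydroxy diketone F4.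
  - IBX in DMSO at 70 °C dehydrogenates C2–C3 to the hydroxy enone F5.
  - Rhodium-catalysed 1,4-addition of boronate 8 ([Rh(OH)(cod)]2, dioxane/H2O, rt) on the convex face of F5 places the styryl group cis to H-3a and gives 17.

**Step 13.**
- **What may go wrong:** syn β-hydride elimination may be slow, because palladium has to reach C2 from the concave face to lie cis to H-3. Protodesilylation back to the ketone could then take over.
- **Fallback:** a main-group syn elimination with the leaving group placed by substrate control. It sets out from 18 and comes back at 19.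
  - PhSeCl (1.0 equiv, CH2Cl2, −78 °C) selenenylates the silyl enol ether at C2 anti to the neighbouring styryl group, that is cis to H-3, and gives the α-phenylselanyl ketone F6.
  - Oxidation with mCPBA (1.0 equiv, −78 °C) and warming to 0 °C triggers selenoxide syn elimination to 19.

**Step 14.**
- **What may go wrong:**
  - The sevenfold ether cleavage may be incomplete.
  - Long exposure to BBr3 may cause acid-induced degradation: an α-ketol shift at C6a, or hydrobromination or Friedel–Crafts cyclisation at the dienone and styryl units.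
  - The pyrogallol ring may oxidise in air during isolation.
- **Fallback:** the protecting groups are exchanged at the most robust bicyclic stage, so that the last step is a mild fluoride deprotection. It sets out from 16 and comes back at 20.
  - BBr3 (CH2Cl2, −78 °C → rt) on 16, which has neither the tertiary alcohol nor the dienone, gives the heptaphenol F7.
  - TBSCl and imidazole in DMF give the heptakis(tert-butyldimethylsilyl) ether F8.
  - The conditions of steps 11, 12 and 13 then give in turn the 6a-hydroxy diketone F9, the bis(trimethylsilyl) compound F10 and the dienone F11.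
  - HF·pyridine in THF at 0 °C removes all eight silyl groups and gives 20.

## Further compounds
F1 | step 10 | 2-[(E)-3-(3,5-dimethoxyphenyl)-1-hydroxy-2-(3,4,5-trimethoxyphenyl)prop-2-enyl]cyclopent-2-en-1-one (racemic carbinol) | O=C1CCC=C1C(O)/C(c1cc(OC)c(OC)c(OC)c1)=C/c1cc(OC)cc(OC)c1
F2 | step 10 | 2-[(E)-3-(3,5-dimethoxyphenyl)-2-(3,4,5-trimethoxyphenyl)prop-2-enoyl]cyclopent-2-en-1-one | O=C1CCC=C1C(=O)/C(c1cc(OC)c(OC)c(OC)c1)=C/c1cc(OC)cc(OC)c1
F3 | step 10 | (3aR,6aR)-4-(3,5-dimethoxyphenyl)-5-(3,4,5-trimethoxyphenyl)-2,3,3a,6a-tetrahydropentalene-1,6-dione | O=C1CC[C@H]2C(c3cc(OC)cc(OC)c3)=C(c3cc(OC)c(OC)c(OC)c3)C(=O)[C@@H]12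
F4 | step 10 | (3aS,6aS)-4-(3,5-dimethoxyphenyl)-6a-hydroxy-5-(3,4,5-trimethoxyphenyl)-2,3,3a,6a-tetrahydropentalene-1,6-dione | O=C1CC[C@H]2C(c3cc(OC)cc(OC)c3)=C(c3cc(OC)c(OC)c(OC)c3)C(=O)[C@@]12O
F5 | step 10 | (3aS,6aS)-4-(3,5-dimethoxyphenyl)-6a-hydroxy-5-(3,4,5-trimethoxyphenyl)-3a,6a-dihydropentalene-1,6-dione | O=C1C=C[C@H]2C(c3cc(OC)cc(OC)c3)=C(c3cc(OC)c(OC)c(OC)c3)C(=O)[C@@]12O
F6 | step 13 | 2-phenylselanyl ketone, 6a-O-trimethylsilyl, selenium cis to H-3 and trans to the styryl group | O=C1[C@@H]([Se]c3ccccc3)[C@H](/C=C/c2cc(OC)cc(OC)c2)[C@H]2C(c3cc(OC)cc(OC)c3)=C(c3cc(OC)c(OC)c(OC)c3)C(=O)[C@@]12O[Si](C)(C)C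
F7 | step 14 | heptaphenol of 16 | O=C1C[C@H](/C=C/c2cc(O)cc(O)c2)[C@H]2C(c3cc(O)cc(O)c3)=C(c3cc(O)c(O)c(O)c3)C(=O)[C@@H]12
F8 | step 14 | heptakis(tert-butyldimethylsilyl) ether of F7 | O=C1C[C@H](/C=C/c2cc(O[Si](C)(C)C(C)(C)C)cc(O[Si](C)(C)C(C)(C)C)c2)[C@H]2C(c3cc(O[Si](C)(C)C(C)(C)C)cc(O[Si](C)(C)C(C)(C)C)c3)=C(c3cc(O[Si](C)(C)C(C)(C)C)c(O[Si](C)(C)C(C)(C)C)c(O[Si](C)(C)C(C)(C)C)c3)C(=O)[C@@H]12
F9 | step 14 | 6a-hydroxy derivative of F8 | O=C1C[C@H](/C=C/c2cc(O[Si](C)(C)C(C)(C)C)cc(O[Si](C)(C)C(C)(C)C)c2)[C@H]2C(c3cc(O[Si](C)(C)C(C)(C)C)cc(O[Si](C)(C)C(C)(C)C)c3)=C(c3cc(O[Si](C)(C)C(C)(C)C)c(O[Si](C)(C)C(C)(C)C)c(O[Si](C)(C)C(C)(C)C)c3)C(=O)[C@@]12O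
F10 | step 14 | C1=C2 trimethylsilyl enol ether and 6a-O-trimethylsilyl ether of F9 | C[Si](C)(C)OC1=C[C@H](/C=C/c2cc(O[Si](C)(C)C(C)(C)C)cc(O[Si](C)(C)C(C)(C)C)c2)[C@H]2C(c3cc(O[Si](C)(C)C(C)(C)C)cc(O[Si](C)(C)C(C)(C)C)c3)=C(c3cc(O[Si](C)(C)C(C)(C)C)c(O[Si](C)(C)C(C)(C)C)c(O[Si](C)(C)C(C)(C)C)c3)C(=O)[C@@]12O[Si](C)(C)C
F11 | step 14 | octasilylated target (seven aryl tert-butyldimethylsilyl ethers, 6a-O-trimethylsilyl) | O=C1C=C(/C=C/c2cc(O[Si](C)(C)C(C)(C)C)cc(O[Si](C)(C)C(C)(C)C)c2)[C@H]2C(c3cc(O[Si](C)(C)C(C)(C)C)cc(O[Si](C)(C)C(C)(C)C)c3)=C(c3cc(O[Si](C)(C)C(C)(C)C)c(O[Si](C)(C)C(C)(C)C)c(O[Si](C)(C)C(C)(C)C)c3)C(=O)[C@@]12O[Si](C)(C)C
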